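**Plan**

- Retrosynthesis: the three MOM ethers (O5, O7, O4′) are removed first. Then C2–C3 and O1–C8a of ring C are cut together, which leaves a fully substituted 2-fluoroaryl methyl ketone (as its enol silane) and 4-(methoxymethoxy)benzaldehyde. The acetyl, methyl and prenyl groups are then cut from the ring of 5-fluororesorcinol.
- Enabling feature: the C4 carbonyl makes C3 a nucleophile (enol silane) and, being ortho to C8a on ring A, makes C8a an SNAr electrophile once it carries fluorine. O5 and O7 are meta to C8a and do not cancel this activation, so ring C can close around the aldehyde C=O, which supplies C2 and O1.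
- Forward: ring A is bought and loaded by three directed metalations (prenyl between the oxygens, then methyl and acetyl next to fluorine). Ring B comes with the aldehyde. Ring C is formed in a one-flask asymmetric Mukaiyama aldol / fluoride-relay SNAr annulation, and global MOM removal ends the route.
- Stereochemistry: the only stereocentre, C2 (S), is set by a chiral oxazaborolidinone catalyst in the aldol C–C bond formation. It is retained in the ring closure because the C2–O bond is neither made nor broken there.

Key step: step 6

Assumption: the oxazaborolidinone made from N-tosyl-D-tryptophan is taken as the antipode that leads the enol silane to the Si face of the aldehyde (which gives 2S); should a model aldol show the opposite sense, the L-tryptophan catalyst is used and nothing else changes.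

**Step 1**
Reactants: 1 5-fluororesorcinol
Product: 2 1-fluoro-3,5-bis(methoxymethoxy)benzene
Conditions: NaH (2.4 equiv), MOMCl (2.4 equiv), DMF, 0 °C → rt
Reagents that add atoms: chloromethyl methyl ether, COCCl
Why: Double Williamson-type O-alkylation of the two phenoxides (MOM protection) should be clean because 1 has no other nucleophilic site, and the two OMOM groups are the directing groups for the metalations that follow.

**Step 2**
Reactants: 2 1-fluoro-3,5-bis(methoxymethoxy)benzene
Product: 4 5-fluoro-1,3-bis(methoxymethoxy)-2-(3-methylbut-2-en-1-yl)benzene, via aryllithium 3 (not isolated)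
Conditions: n-BuLi (1.1 equiv), TMEDA (1.1 equiv), Et2O, 0 °C; then CuI (10 mol %), prenyl bromide (1.3 equiv), THF, −78 °C → rt
Reagents that add atoms: 1-bromo-3-methylbut-2-ene (prenyl bromide), CC(C)=CCBr
Why: Directed ortho-metalation: in ether the butyllithium is held by both OMOM groups and should remove the ring hydrogen between them, and copper-catalysed substitution of the aryllithium on prenyl bromide at the primary carbon (SN2, not SN2′) gives the linear prenyl group.

**Step 3**
Reactants: 4 5-fluoro-1,3-bis(methoxymethoxy)-2-(3-methylbut-2-en-1-yl)benzene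
Product: 6 1-fluoro-3,5-bis(methoxymethoxy)-2-methyl-4-(3-methylbut-2-en-1-yl)benzene, via aryllithium 5 (not isolated)
Conditions: n-BuLi (1.1 equiv), TMEDA, THF, −78 °C; then MeI (2 equiv), −78 → −40 °C
Reagents that add atoms: iodomethane, CI
Why: Directed ortho-metalation of one of the two equivalent ring C–H bonds left, each acidified by the adjacent fluorine and chelated by the adjacent OMOM group, followed by SN2 methylation of the aryllithium; −78 °C keeps the ortho-fluoroaryllithium from losing LiF.

**Step 4**
Reactants: 6 1-fluoro-3,5-bis(methoxymethoxy)-2-methyl-4-(3-methylbut-2-en-1-yl)benzene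
Product: 9 1-[2-fluoro-4,6-bis(methoxymethoxy)-3-methyl-5-(3-methylbut-2-en-1-yl)phenyl]ethan-1-one, via aryllithium 7 (not isolated), via lithium hemiaminal alkoxide 8 (not isolated)
Conditions: n-BuLi (1.1 equiv), TMEDA, THF, −78 °C; then MeC(O)N(OMe)Me (1.5 equiv), −78 → −20 °C; then H2O
Reagents that add atoms: N-methoxy-N-methylacetamide, CON(C)C(C)=O
Why: The single remaining ring C–H, again between F and OMOM, is lithiated (directed ortho-metalation) and the aryllithium adds once to the N-methoxy-N-methylamide, whose chelated tetrahedral adduct 8 survives until the aqueous quench (Weinreb ketone synthesis), so no tertiary alcohol forms.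

**Step 5**
Reactants: 9 1-[2-fluoro-4,6-bis(methoxymethoxy)-3-methyl-5-(3-methylbut-2-en-1-yl)phenyl]ethan-1-one
Product: 11 {1-[2-fluoro-4,6-bis(methoxymethoxy)-3-methyl-5-(3-methylbut-2-en-1-yl)phenyl]ethenyl}oxy(trimethyl)silane, via lithium enolate 10 (not isolated)
Conditions: LiHMDS (1.2 equiv), THF, −78 °C; then TMSCl (1.5 equiv), −78 → 0 °C; pentane, filtration under argon, concentration, used at once
Reagents that add atoms: chlorotrimethylsilane, C[Si](C)(C)Cl
Why: Kinetic deprotonation of the only enolisable position (the acetyl CH3) by a hindered amide base and O-silylation of the lithium enolate (enol silane formation) should give the terminal enol ether, while the C–F bond is inert to LiHMDS at −78 °C.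

**Step 6**
Reactants: 11 {1-[2-fluoro-4,6-bis(methoxymethoxy)-3-methyl-5-(3-methylbut-2-en-1-yl)phenyl]ethenyl}oxy(trimethyl)silane; 12 4-(methoxymethoxy)benzaldehyde
Product: 15 (2S)-5,7-bis(methoxymethoxy)-2-[4-(methoxymethoxy)phenyl]-8-methyl-6-(3-methylbut-2-en-1-yl)-2,3-dihydro-4H-chromen-4-one, via aldol silyl ether 13 (not isolated), via ammonium alkoxide 14 (not isolated)
Conditions: (R)-2-butyl-4-(indol-3-ylmethyl)-3-tosyl-1,3,2-oxazaborolidin-5-one (20 mol %, from N-Ts-D-tryptophan and n-BuB(OH)2), EtCN, −78 → −40 °C; then tetrabutylammonium difluorotriphenylsilicate (TBAT, 0.4 equiv), THF, −78 → 0 °C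
Reagents that add atoms: none
Why: Proposed new method: the boron-bound aldehyde is attacked by enol silane 11 through an open transition state (Mukaiyama aldol) and silyl transfer gives the β-silyloxy ketone 13; fluoride then removes the silyl group, and the alkoxide 14 adds to C8a, the fluorine-bearing ring carbon ortho to the ketone, and expels fluoride through a Meisenheimer intermediate, so that each ring closure returns the fluoride for the next desilylation and only Me3SiF is lost. The closest known reaction types are the oxazaborolidinone-catalysed Mukaiyama aldol of aryl methyl ketone enol silanes, with its aldol–dihydropyranone annulation variant, and the fluoride-catalysed SNAr etherification of activated aryl fluorides with silyl ethers; their coupling in one flask on a 2-fluoroaryl ketone is the new element. Ring C closes by intramolecular addition–elimination at an aromatic carbon, a six-membered 6-endo-trig closure in which the C8a=C4a bond that passes the charge to the C4 carbonyl lies inside the new ring. C2 is set in the aldol step by the catalyst, whose indole shields one face of the coordinated aldehyde so that C3 adds to the Si face, and it is carried through the ring closure unchanged because the C2–O bond is neither made nor broken there. The step needs face selectivity at the aldehyde, attack of the alkoxide at the fluorinated ortho carbon and not at the OMOM-bearing one, and ring closure faster than retro-aldol cleavage or β-elimination of the silyloxy group. The substrate secures the site selectivity (fluoride is the only nucleofuge, the C4 carbonyl is ortho to it, and O5 and O7 are meta to C8a and cannot donate into it), while the cold aprotic medium is meant to hold back retro-aldol cleavage and the low standing concentration of alkoxide under catalytic fluoride to hold back intermolecular β-elimination.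

**Step 7**
Reactants: 15 (2S)-5,7-bis(methoxymethoxy)-2-[4-(methoxymethoxy)phenyl]-8-methyl-6-(3-methylbut-2-en-1-yl)-2,3-dihydro-4H-chromen-4-one
Product: 16 (2S)-5,7-dihydroxy-2-(4-hydroxyphenyl)-8-methyl-6-(3-methylbut-2-en-1-yl)-2,3-dihydro-4H-chromen-4-one
Conditions: HCl (1.25 M in MeOH, 10 equiv), MeOH/THF 3:1, 40 °C, stopped at full conversion
Reagents that add atoms: none
Why: Acid-catalysed acetal exchange with methanol (MOM methanolysis) releases the three phenols as dimethoxymethane leaves; the C2 stereocentre should be kept because the ring-opening to the chalcone that racemises flavanones is base-promoted, and the low acid strength and temperature are chosen so that the prenyl alkene is not protonated towards chroman formation.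

**Compound list**

1 | 5-fluororesorcinol (5-fluorobenzene-1,3-diol) | Oc1cc(O)cc(F)c1 | starting material
2 | 1-fluoro-3,5-bis(methoxymethoxy)benzene | COCOc1cc(F)cc(OCOC)c1 | intermediate
3 | [4-fluoro-2,6-bis(methoxymethoxy)phenyl]lithium | [Li]c1c(OCOC)cc(F)cc1OCOC | intermediate
4 | 5-fluoro-1,3-bis(methoxymethoxy)-2-(3-methylbut-2-en-1-yl)benzene | CC(C)=CCc1c(OCOC)cc(F)cc1OCOC | intermediate
5 | [2-fluoro-4,6-bis(methoxymethoxy)-5-(3-methylbut-2-en-1-yl)phenyl]lithium | [Li]c1c(F)cc(OCOC)c(CC=C(C)C)c1OCOC | intermediate
6 | 1-fluoro-3,5-bis(methoxymethoxy)-2-methyl-4-(3-methylbut-2-en-1-yl)benzene | CC(C)=CCc1c(OCOC)cc(F)c(C)c1OCOC | intermediate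
7 | [2-fluoro-4,6-bis(methoxymethoxy)-3-methyl-5-(3-methylbut-2-en-1-yl)phenyl]lithium | [Li]c1c(F)c(C)c(OCOC)c(CC=C(C)C)c1OCOC | intermediate
8 | lithium 1-[2-fluoro-4,6-bis(methoxymethoxy)-3-methyl-5-(3-methylbut-2-en-1-yl)phenyl]-1-[methoxy(methyl)amino]ethan-1-olate (tetrahedral adduct, racemic) | CON(C)C(C)(O[Li])c1c(F)c(C)c(OCOC)c(CC=C(C)C)c1OCOC | intermediate
9 | 1-[2-fluoro-4,6-bis(methoxymethoxy)-3-methyl-5-(3-methylbut-2-en-1-yl)phenyl]ethan-1-one | CC(=O)c1c(F)c(C)c(OCOC)c(CC=C(C)C)c1OCOC | intermediate
10 | lithium 1-[2-fluoro-4,6-bis(methoxymethoxy)-3-methyl-5-(3-methylbut-2-en-1-yl)phenyl]ethen-1-olate | [Li]OC(=C)c1c(F)c(C)c(OCOC)c(CC=C(C)C)c1OCOC | intermediate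
11 | {1-[2-fluoro-4,6-bis(methoxymethoxy)-3-methyl-5-(3-methylbut-2-en-1-yl)phenyl]ethenyl}oxy(trimethyl)silane | C=C(O[Si](C)(C)C)c1c(F)c(C)c(OCOC)c(CC=C(C)C)c1OCOC | intermediate
12 | 4-(methoxymethoxy)benzaldehyde | COCOc1ccc(C=O)cc1 | starting material
13 | (3S)-1-[2-fluoro-4,6-bis(methoxymethoxy)-3-methyl-5-(3-methylbut-2-en-1-yl)phenyl]-3-[4-(methoxymethoxy)phenyl]-3-[(trimethylsilyl)oxy]propan-1-one | CC(C)=CCc1c(OCOC)c(C)c(F)c(c1OCOC)C(=O)C[C@@H](c1ccc(OCOC)cc1)O[Si](C)(C)C | intermediate
14 | tetrabutylammonium (1S)-3-[2-fluoro-4,6-bis(methoxymethoxy)-3-methyl-5-(3-methylbut-2-en-1-yl)phenyl]-1-[4-(methoxymethoxy)phenyl]-3-oxopropan-1-olate | CC(C)=CCc1c(OCOC)c(C)c(F)c(c1OCOC)C(=O)C[C@@H](c1ccc(OCOC)cc1)[O-].CCCC[N+](CCCC)(CCCC)CCCC | intermediate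
15 | (2S)-5,7-bis(methoxymethoxy)-2-[4-(methoxymethoxy)phenyl]-8-methyl-6-(3-methylbut-2-en-1-yl)-2,3-dihydro-4H-chromen-4-one | CC(C)=CCc1c(OCOC)c(C)c2c(c1OCOC)C(=O)C[C@@H](c1ccc(OCOC)cc1)O2 | intermediate
16 | (2S)-5,7-dihydroxy-2-(4-hydroxyphenyl)-8-methyl-6-(3-methylbut-2-en-1-yl)-2,3-dihydro-4H-chromen-4-one (5,7,4'-trihydroxy-8-methyl-6-prenylflavanone) | CC(C)=CCc1c(O)c(C)c2c(c1O)C(=O)C[C@@H](c1ccc(O)cc1)O2 | target

**Step count**

Total steps: 7. Longest linear sequence: 7 (1 → 16).

**Steps most likely to fail**

Step 6 (proposed new method). The alkoxide 14 may undergo retro-aldol cleavage and recombine without the catalyst, which would erode the enantiopurity. β-Elimination of the silyloxy group may compete, or the SNAr may be too slow at the electron-rich, doubly ortho-substituted ring. The fallback uses known chemistry and sets out from ketone 9. Claisen condensation of its lithium enolate (LiHMDS, THF, −78 → 0 °C) with methyl 4-(methoxymethoxy)benzoate should give 1-[2-fluoro-4,6-bis(methoxymethoxy)-3-methyl-5-(3-methylbut-2-en-1-yl)phenyl]-3-[4-(methoxymethoxy)phenyl]propane-1,3-dione F1. K2CO3 in DMF at 80 °C should then close ring C by SNAr of the enol oxygen on the C–F carbon, the usual chromone closure of 2-fluoroaryl 1,3-diketones, to give 5,7-bis(methoxymethoxy)-2-[4-(methoxymethoxy)phenyl]-8-methyl-6-(3-methylbut-2-en-1-yl)-4H-chromen-4-one F2. Asymmetric conjugate reduction of the C2=C3 bond with a chiral bisphosphine–copper hydride catalyst (Cu(OAc)2, the DTBM-SEGPHOS antipode that gives 2S, a hydrosilane, t-BuOH, toluene) leaves the prenyl alkene alone and comes back to the route at 15.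

Step 2. Metalation may occur next to fluorine instead of between the two OMOM groups, or at both kinds of site. The fallback sets out from 1 and replaces deprotonation by halogen–metal exchange. Iodination with I2/NaHCO3 in water, which places iodine between the two hydroxyl groups of resorcinols, should give 5-fluoro-2-iodobenzene-1,3-diol F3. NaH/MOMCl should give 5-fluoro-2-iodo-1,3-bis(methoxymethoxy)benzene F4. Iodine–lithium exchange with n-BuLi at −78 °C then gives aryllithium 3 with no choice of site, and the route continues from 3 as in step 2.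

Step 4. The hindered aryllithium 7 may take a proton from the acetyl CH3 of the amide instead of adding to it, or may lose LiF (aryne formation) if the slow addition forces warming. The fallback sets out from aryllithium 7 and separates C–C bond formation from the oxidation level. A quench at −78 °C with acetaldehyde, a small and fast electrophile, should give 1-[2-fluoro-4,6-bis(methoxymethoxy)-3-methyl-5-(3-methylbut-2-en-1-yl)phenyl]ethan-1-ol F5. Oxidation with DMP/NaHCO3 in CH2Cl2 comes back to the route at 9.

**Further compounds**

F1 | step 6 | 1-[2-fluoro-4,6-bis(methoxymethoxy)-3-methyl-5-(3-methylbut-2-en-1-yl)phenyl]-3-[4-(methoxymethoxy)phenyl]propane-1,3-dione | CC(C)=CCc1c(OCOC)c(C)c(F)c(c1OCOC)C(=O)CC(=O)c1ccc(OCOC)cc1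
F2 | step 6 | 5,7-bis(methoxymethoxy)-2-[4-(methoxymethoxy)phenyl]-8-methyl-6-(3-methylbut-2-en-1-yl)-4H-chromen-4-one | CC(C)=CCc1c(OCOC)c(C)c2oc(-c3ccc(OCOC)cc3)cc(=O)c2c1OCOC
F3 | step 2 | 5-fluoro-2-iodobenzene-1,3-diol | Oc1cc(F)cc(O)c1I
F4 | step 2 | 5-fluoro-2-iodo-1,3-bis(methoxymethoxy)benzene | COCOc1cc(F)cc(OCOC)c1I
F5 | step 4 | 1-[2-fluoro-4,6-bis(methoxymethoxy)-3-methyl-5-(3-methylbut-2-en-1-yl)phenyl]ethan-1-ol (racemic) | CC(O)c1c(F)c(C)c(OCOC)c(CC=C(C)C)c1OCOC
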